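## Retrosynthetic overview
1. One final operation unmasks three latent alcohols: the C8-vinyl group (→ C9H2OH), an aryloxymalonate (→ 2-O-glyceryl unit) and a TES ether (→ side-chain OH).
2. The key disconnection is C7–C8. The ring A aldehyde carbon is joined to C8 acting as an α-aryloxy carbanion (d1 synthon). This carbanion is a lithiated allyl aryl ether relayed through a (Z)-γ-aryloxyallyl-B(Ipc)2 reagent. It already carries all of ring B and sets C7 and C8 together.
3. The ring A fragment comes from syringaldehyde and dimethyl chloromalonate. The ring B fragment comes from 4-allyl-2,6-dimethoxyphenol by hydroboration, O-allylation and silylation.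
4. No ring is formed, because both benzene rings are bought.

Assumption: the SMILES is read as (7R,8R), threo. Lignan numbering is used: C7 is the benzylic carbinol carbon, C8 the aryloxy-bearing carbon and C9 the CH2OH carbon. The 2-O-glyceryl unit is achiral.

## Route

Step 1
Reactants: 1 syringaldehyde (4-hydroxy-3,5-dimethoxybenzaldehyde); 2 dimethyl chloromalonate
Product: 3 dimethyl 2-(4-formyl-2,6-dimethoxyphenoxy)propanedioate
Conditions: K2CO3 (1.5 equiv), MeCN, 60 °C
Reagents that add atoms: dimethyl chloromalonate (2), COC(=O)C(Cl)C(=O)OC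
Why: This is a Williamson-type SN2 O-alkylation in which the acidic phenol (pKa about 7) is fully ionised by K2CO3 and displaces the doubly carbonyl-activated chloride, as guaiacol-type phenols are known to do with chloromalonates, and no stereocentre is formed.

Step 2
Reactants: 4 4-allyl-2,6-dimethoxyphenol
Product: 6 4-(3-hydroxypropyl)-2,6-dimethoxyphenol (dihydrosinapyl alcohol), via bis-boryl adduct 5 (not isolated)
Conditions: 9-BBN (2.2 equiv), THF, 0 °C → rt; then 3 M aq NaOH, 30% H2O2, 0 °C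
Reagents that add atoms: hydrogen peroxide, OO
Why: In this Brown hydroboration–oxidation the bulky 9-BBN adds anti-Markovnikov to the terminal alkene (one further equivalent is taken up by the phenol O–H and released again on work-up), and the short, cold oxidation spares the electron-rich phenol.

Step 3
Reactants: 6 4-(3-hydroxypropyl)-2,6-dimethoxyphenol; 7 allyl bromide
Product: 8 3-[3,5-dimethoxy-4-(prop-2-en-1-yloxy)phenyl]propan-1-ol
Conditions: K2CO3, acetone, reflux
Reagents that add atoms: allyl bromide (7), C=CCBr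
Why: This Williamson ether synthesis is chemoselective because K2CO3 ionises only the phenol and leaves the primary alcohol untouched, and 56 °C is far below the Claisen rearrangement threshold.

Step 4
Reactants: 8 3-[3,5-dimethoxy-4-(prop-2-en-1-yloxy)phenyl]propan-1-ol
Product: 9 triethyl{3-[3,5-dimethoxy-4-(prop-2-en-1-yloxy)phenyl]propoxy}silane
Conditions: TESCl, imidazole, CH2Cl2, 0 °C → rt
Reagents that add atoms: chlorotriethylsilane, CC[Si](Cl)(CC)CC
Why: This standard imidazole-promoted silylation of the only OH gives a TES ether that tolerates s-BuLi and BF3·OEt2 at −78 °C yet is cleaved by dilute acid at the end.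

Step 5 (key step)
Reactants: 9 triethyl{3-[3,5-dimethoxy-4-(prop-2-en-1-yloxy)phenyl]propoxy}silane; 3 dimethyl 2-(4-formyl-2,6-dimethoxyphenoxy)propanedioate
Product: 14 dimethyl 2-(4-{(1R,2R)-2-[2,6-dimethoxy-4-(3-triethylsilyloxypropyl)phenoxy]-1-hydroxybut-3-en-1-yl}-2,6-dimethoxyphenoxy)propanedioate, via allyllithium 10 (not isolated), via borate complex 11 (not isolated), via allylborane 12 (not isolated), via borinate 13 (not isolated)
Conditions: 9, s-BuLi (1.05 equiv), THF, −78 °C, 45 min; (−)-Ipc2BOMe [from (+)-α-pinene] (1.1 equiv), −78 °C, 1 h; BF3·OEt2 (1.35 equiv), then 3 (1.0 equiv), −78 °C, 4 h; pH 7 phosphate buffer, MeOH, 30% H2O2, 0 °C → rt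
Reagents that add atoms: none
Why: In this Brown asymmetric (Z)-γ-alkoxyallylboration, deprotonation turns the oxygen-bearing C8 (by nature an acceptor carbon like the aldehyde carbon C7) into an O-chelated (Z)-oxyallyl anion that boron captures at its remote terminus, so the borane delivers C8 as the nucleophile through a closed chair transition state in which the Z geometry gives the syn (threo) relationship and the (+)-α-pinene-derived Ipc groups direct attack to the Si face of 3 (the sense that gives (S)-1-phenylbut-3-en-1-ol from benzaldehyde), setting (7R,8R) in one step with an expected dr of at least 95:5 and about 90% ee, while the esters are inert to the allylborane and survive the neutral oxidative work-up.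

Step 6
Reactants: 14 dimethyl 2-(4-{(1R,2R)-2-[2,6-dimethoxy-4-(3-triethylsilyloxypropyl)phenoxy]-1-hydroxybut-3-en-1-yl}-2,6-dimethoxyphenoxy)propanedioate
Product: 17 (1R,2R)-1-{4-[(1,3-dihydroxypropan-2-yl)oxy]-3,5-dimethoxyphenyl}-2-[4-(3-hydroxypropyl)-2,6-dimethoxyphenoxy]propane-1,3-diol (target), via aldehyde 15 (not isolated), via TES tetraol 16 (not isolated)
Conditions: O3/O2, CH2Cl2/MeOH (3:1), Sudan Red 7B end point, −78 °C, N2 purge; NaBH4 (12 equiv), −78 °C → rt, 16 h; 1 M aq HCl to pH 2, 0 °C → rt, 1 h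
Reagents that add atoms: ozone, [O-][O+]=O
Why: Criegee ozonolysis of the only alkene (stopped by the dye before the arenes react) gives aldehyde 15, which NaBH4 reduces at −78 °C before C8 can epimerise or undergo retro-aldol cleavage, the excess NaBH4 in CH2Cl2/MeOH then reduces the α-aryloxy-activated malonate esters to the 1,3-diol (a known malonate-to-diol reduction), and brief dilute acid hydrolyses the primary TES ether without ionising the non-phenolic benzylic alcohol, so neither stereocentre is touched.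

## Compound list
1 | syringaldehyde | COc1cc(C=O)cc(OC)c1O | starting material
2 | dimethyl chloromalonate | COC(=O)C(Cl)C(=O)OC | starting material
3 | dimethyl 2-(4-formyl-2,6-dimethoxyphenoxy)propanedioate | COC(=O)C(Oc1c(OC)cc(C=O)cc1OC)C(=O)OC | intermediate
4 | 4-allyl-2,6-dimethoxyphenol | C=CCc1cc(OC)c(O)c(OC)c1 | starting material
5 | 9-{3-[4-(9-borabicyclo[3.3.1]nonan-9-yloxy)-3,5-dimethoxyphenyl]propyl}-9-borabicyclo[3.3.1]nonane | COc1cc(CCCB2C3CCCC2CCC3)cc(OC)c1OB1C2CCCC1CCC2 | intermediate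
6 | 4-(3-hydroxypropyl)-2,6-dimethoxyphenol | COc1cc(CCCO)cc(OC)c1O | intermediate
7 | allyl bromide | C=CCBr | starting material
8 | 3-[3,5-dimethoxy-4-(prop-2-en-1-yloxy)phenyl]propan-1-ol | C=CCOc1c(OC)cc(CCCO)cc1OC | intermediate
9 | triethyl{3-[3,5-dimethoxy-4-(prop-2-en-1-yloxy)phenyl]propoxy}silane | C=CCOc1c(OC)cc(CCCO[Si](CC)(CC)CC)cc1OC | intermediate
10 | (Z)-3-{2,6-dimethoxy-4-[3-(triethylsilyloxy)propyl]phenoxy}allyllithium | [Li]C/C=C\Oc1c(OC)cc(CCCO[Si](CC)(CC)CC)cc1OC | intermediate
11 | lithium [(Z)-3-aryloxyallyl](methoxy)bis(isopinocampheyl)borate, Ipc from (+)-α-pinene | [Li+].CO[B-](C/C=C\Oc1c(OC)cc(CCCO[Si](CC)(CC)CC)cc1OC)([C@@H]1C[C@@H]2C[C@H]([C@H]1C)C2(C)C)[C@@H]1C[C@@H]2C[C@H]([C@H]1C)C2(C)C | intermediate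
12 | [(Z)-3-aryloxyallyl]bis(isopinocampheyl)borane, Ipc from (+)-α-pinene | COc1cc(CCCO[Si](CC)(CC)CC)cc(OC)c1O/C=C\CB([C@@H]1C[C@@H]2C[C@H]([C@H]1C)C2(C)C)[C@@H]1C[C@@H]2C[C@H]([C@H]1C)C2(C)C | intermediate
13 | bis(isopinocampheyl)borinate ester of 14 at the C7 oxygen | COc1cc([C@@H](OB([C@@H]3C[C@@H]4C[C@H]([C@H]3C)C4(C)C)[C@@H]3C[C@@H]4C[C@H]([C@H]3C)C4(C)C)[C@@H](C=C)Oc2c(OC)cc(CCCO[Si](CC)(CC)CC)cc2OC)cc(OC)c1OC(C(=O)OC)C(=O)OC | intermediate
14 | dimethyl 2-(4-{(1R,2R)-2-[2,6-dimethoxy-4-(3-triethylsilyloxypropyl)phenoxy]-1-hydroxybut-3-en-1-yl}-2,6-dimethoxyphenoxy)propanedioate | COc1cc([C@@H](O)[C@@H](C=C)Oc2c(OC)cc(CCCO[Si](CC)(CC)CC)cc2OC)cc(OC)c1OC(C(=O)OC)C(=O)OC | intermediate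
15 | dimethyl 2-(4-{(1R,2S)-2-[2,6-dimethoxy-4-(3-triethylsilyloxypropyl)phenoxy]-1-hydroxy-3-oxopropyl}-2,6-dimethoxyphenoxy)propanedioate | COc1cc([C@@H](O)[C@@H](C=O)Oc2c(OC)cc(CCCO[Si](CC)(CC)CC)cc2OC)cc(OC)c1OC(C(=O)OC)C(=O)OC | intermediate
16 | (1R,2R)-1-{4-[(1,3-dihydroxypropan-2-yl)oxy]-3,5-dimethoxyphenyl}-2-{2,6-dimethoxy-4-[3-(triethylsilyloxy)propyl]phenoxy}propane-1,3-diol | COc1cc([C@@H](O)[C@@H](CO)Oc2c(OC)cc(CCCO[Si](CC)(CC)CC)cc2OC)cc(OC)c1OC(CO)CO | intermediate
17 | (1R,2R)-1-{4-[(1,3-dihydroxypropan-2-yl)oxy]-3,5-dimethoxyphenyl}-2-[4-(3-hydroxypropyl)-2,6-dimethoxyphenoxy]propane-1,3-diol | COc1cc([C@@H](O)[C@@H](CO)Oc2c(OC)cc(CCCO)cc2OC)cc(OC)c1OC(CO)CO | target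

## Step count and risks
Total step count: 6. Longest linear sequence: 5 steps (4 → 6 → 8 → 9 → 14 → 17).

**Highest risk: step 5.** Metalation of the hindered aryl allyl ether 9 may compete with ring lithiation or Wittig-type rearrangement of 10, and the Z geometry could erode.
- The fallback sets out from 6 and makes the same allylborane without any strong base.
- Compound 6 is O-propargylated (propargyl bromide, K2CO3, acetone) to 3-[3,5-dimethoxy-4-(prop-2-yn-1-yloxy)phenyl]propan-1-ol F1.
- F1 is silylated (TESCl, imidazole) to triethyl{3-[3,5-dimethoxy-4-(prop-2-yn-1-yloxy)phenyl]propoxy}silane F2.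
- F2 is isomerised with catalytic KOt-Bu in THF to the aryloxyallene triethyl{3-[3,5-dimethoxy-4-(propa-1,2-dien-1-yloxy)phenyl]propoxy}silane F3.
- Kinetically controlled hydroboration of the terminal double bond of F3 with (−)-Ipc2BH, made from (+)-α-pinene, at −40 °C places boron on the CH2 terminus from the face away from the aryloxy group. This gives the (Z)-allylborane 12.
- The route is rejoined at 12 by adding aldehyde 3 directly.

**Second risk: step 6.** Ozone may attack the two trialkoxyarenes, and the one-pot ester reduction may stall.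
- The fallback sets out from 14 and avoids ozone by working in stages.
- OsO4 (cat.)/NMO in acetone/water gives the dihydroxylated compound dimethyl 2-(4-{(1R,2S)-2-[2,6-dimethoxy-4-(3-triethylsilyloxypropyl)phenoxy]-1,3,4-trihydroxybutyl}-2,6-dimethoxyphenoxy)propanedioate F4. It forms as an inconsequential epimer mixture at the new carbinol carbon.
- NaIO4 in THF/pH 7 buffer cleaves only the free 1,2-diol of F4 and gives aldehyde 15.
- Brief NaBH4 at 0 °C gives the C9 alcohol dimethyl 2-(4-{(1R,2R)-2-[2,6-dimethoxy-4-(3-triethylsilyloxypropyl)phenoxy]-1,3-dihydroxypropyl}-2,6-dimethoxyphenoxy)propanedioate F5.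
- LiBH4 in THF/MeOH reduces both esters of F5 and gives 16.
- The route is rejoined at 16, before the acid stage.

**Third risk: step 1.** The di-ortho-substituted, weakly nucleophilic phenoxide of 1 may react sluggishly, or by halophilic attack, with the secondary chloride.
- The fallback sets out from 1 and replaces the SN2 reaction by a carbenoid O–H insertion.
- Dimethyl diazomalonate F6 is made from dimethyl malonate by diazo transfer.
- F6 is added slowly to 1 with Rh2(OAc)4 (1 mol%) in CH2Cl2 at 40 °C. Insertion into the phenol O–H bond outruns carbonyl ylide formation and gives 3 directly.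
- The route is rejoined at 3.

## Further compounds
F1 | step 5 | 3-[3,5-dimethoxy-4-(prop-2-yn-1-yloxy)phenyl]propan-1-ol | C#CCOc1c(OC)cc(CCCO)cc1OC
F2 | step 5 | triethyl{3-[3,5-dimethoxy-4-(prop-2-yn-1-yloxy)phenyl]propoxy}silane | C#CCOc1c(OC)cc(CCCO[Si](CC)(CC)CC)cc1OC
F3 | step 5 | triethyl{3-[3,5-dimethoxy-4-(propa-1,2-dien-1-yloxy)phenyl]propoxy}silane | C=C=COc1c(OC)cc(CCCO[Si](CC)(CC)CC)cc1OC
F4 | step 6 | dimethyl 2-(4-{(1R,2S)-2-[2,6-dimethoxy-4-(3-triethylsilyloxypropyl)phenoxy]-1,3,4-trihydroxybutyl}-2,6-dimethoxyphenoxy)propanedioate | COc1cc([C@@H](O)[C@@H](C(O)CO)Oc2c(OC)cc(CCCO[Si](CC)(CC)CC)cc2OC)cc(OC)c1OC(C(=O)OC)C(=O)OC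
F5 | step 6 | dimethyl 2-(4-{(1R,2R)-2-[2,6-dimethoxy-4-(3-triethylsilyloxypropyl)phenoxy]-1,3-dihydroxypropyl}-2,6-dimethoxyphenoxy)propanedioate | COc1cc([C@@H](O)[C@@H](CO)Oc2c(OC)cc(CCCO[Si](CC)(CC)CC)cc2OC)cc(OC)c1OC(C(=O)OC)C(=O)OC
F6 | step 1 | dimethyl diazomalonate | COC(=O)C(=[N+]=[N-])C(=O)OC
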